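**Plan**
- Cuts, in retrosynthetic order: the C8 O–CH3 bond (the phenol is carried as its methyl ether); the lactone O2–C1 bond (opened to a C3 carbinol and a C1 diethylamide); then, after a C1'=C2' double bond is put back, the C3–C1' bond, which separates an arylacetaldehyde (arene with C1, C4 and C3) from the complete chain C1'–C11' as a terminal alkyne.
- Enabling feature: C3, the oxygen-bearing sp3 carbon of the lactone ring, is bonded directly to chain carbon C1'. It can therefore be made as a secondary carbinol by adding a C1' alkenyl nucleophile to a C3 aldehyde, and the C1'=C2' alkene left behind is simply saturated.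
- Forward order: arene fragment (amide, ortho-allylation, ozonolysis) and chain fragment (resolved epoxide, Grignard opening, O-silylation, alkyne unmasking); the chain is joined at C3–C1' by catalytic asymmetric alkenylzinc addition; hydrogenation; the only ring that is built, the lactone, closes afterwards by O2–C1 acyl transfer; the C8 methyl ether is cleaved last.
- Stereochemistry: C6' (S) comes from (S)-1,2-epoxyheptane obtained by hydrolytic kinetic resolution; C3 (R in the target) is set by the chiral amino alcohol catalyst in the alkenylzinc addition and is retained in the lactonisation.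

Key step: step 8

Remark: positions follow 3,4-dihydroisocoumarin numbering (C1 lactone carbonyl, O2, C3, C4, C8 phenol carbon), with C1'–C11' for the side chain; the target is read as (3R,6'S).

**Step 1**
Reactants: 1 2,4-dimethoxybenzoic acid
Product: 3 N,N-diethyl-2,4-dimethoxybenzamide, via 2,4-dimethoxybenzoyl chloride 2 (not isolated)
Conditions: (COCl)2, DMF (cat.), CH2Cl2, 0 °C → rt; then Et2NH, Et3N, CH2Cl2, 0 °C → rt
Reagents that add atoms: diethylamine, CCNCC
Why: Acid chloride formation followed by amidation is the standard route to tertiary benzamides, and the diethylamide serves first as the ortho-directing group and later as the acyl donor for the lactone.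

**Step 2**
Reactants: 3 N,N-diethyl-2,4-dimethoxybenzamide; 4 allyl bromide
Product: 7 N,N-diethyl-2,4-dimethoxy-6-(prop-2-en-1-yl)benzamide, via aryllithium 5 (not isolated), via arylmagnesium bromide 6 (not isolated)
Conditions: s-BuLi, TMEDA, THF, −78 °C; MgBr2·OEt2, −78 °C; then 4, −78 °C → rt
Reagents that add atoms: none
Why: In this directed ortho-metalation the tertiary amide should steer s-BuLi/TMEDA to C6, the only position ortho to it, in preference to the site between the two methoxy groups, and lithium-to-magnesium exchange before allylation suppresses halogen–metal exchange and proton transfer.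

**Step 3**
Reactants: 7 N,N-diethyl-2,4-dimethoxy-6-(prop-2-en-1-yl)benzamide
Product: 9 N,N-diethyl-2,4-dimethoxy-6-(2-oxoethyl)benzamide, via secondary ozonide 8 (not isolated)
Conditions: O3, CH2Cl2, −78 °C (stopped at the first blue tint); then Me2S, −78 °C → rt; used without storage
Reagents that add atoms: ozone, [O-][O+]=O
Why: Ozonolysis (cycloaddition, cycloreversion and recombination to the ozonide) with reductive cleavage by dimethyl sulfide should give the arylacetaldehyde, because the monosubstituted alkene is expected to react faster than the arene when ozone is dosed only to the end point.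

**Step 4**
Reactants: 10 rac-1,2-epoxyheptane
Product: 11 (S)-1,2-epoxyheptane
Conditions: (S,S)-(salen)Co(OAc) (0.5 mol%; trivalent cobalt; salen = N,N'-bis(3,5-di-tert-butylsalicylidene)cyclohexane-1,2-diamine dianion), H2O (0.55 equiv), neat, 0 °C → rt; distillation
Reagents that add atoms: none
Why: In the Jacobsen hydrolytic kinetic resolution this catalyst enantiomer should hydrolyse the (R)-epoxide selectively and leave the (S)-epoxide, which is distilled from the diol and supplies C6' of the target.

**Step 5**
Reactants: 11 (S)-1,2-epoxyheptane; 12 4-bromo-1-(trimethylsilyl)but-1-yne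
Product: 14 (6S)-1-(trimethylsilyl)undec-1-yn-6-ol, via Grignard reagent 13 (not isolated)
Conditions: 12, Mg, THF, rt → 45 °C; then CuI (10 mol%), 11, THF, −30 → 0 °C; aq. NH4Cl
Reagents that add atoms: none
Why: Copper-catalysed Grignard opening of a terminal epoxide is an SN2 attack at the unsubstituted carbon, so the C–O bond at the stereocentre is untouched and the (S) configuration is carried over, while the C-silyl group keeps the alkyne from being deprotonated.

**Step 6**
Reactants: 14 (6S)-1-(trimethylsilyl)undec-1-yn-6-ol
Product: 15 (6S)-6-(tert-butyldimethylsilyloxy)-1-(trimethylsilyl)undec-1-yne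
Conditions: TBSCl, imidazole, DMF, rt
Reagents that add atoms: tert-butyldimethylsilyl chloride, CC(C)(C)[Si](C)(C)Cl
Why: Standard silyl ether formation protects the C6' oxygen against the borane and organozinc reagents of the coupling.

**Step 7**
Reactants: 15 (6S)-6-(tert-butyldimethylsilyloxy)-1-(trimethylsilyl)undec-1-yne
Product: 16 (6S)-6-(tert-butyldimethylsilyloxy)undec-1-yne
Conditions: K2CO3 (cat.), MeOH, rt
Reagents that add atoms: none
Why: Base-catalysed methanolysis of the alkynyl C–Si bond (protodesilylation) is selective for the alkynylsilane, and the hindered secondary silyl ether is expected to survive.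

**Step 8**
Reactants: 16 (6S)-6-(tert-butyldimethylsilyloxy)undec-1-yne; 9 N,N-diethyl-2,4-dimethoxy-6-(2-oxoethyl)benzamide
Product: 19 N,N-diethyl-2-[(2S,3E,8S)-8-(tert-butyldimethylsilyloxy)-2-hydroxytridec-3-en-1-yl]-4,6-dimethoxybenzamide, via alkenylborane 17 (not isolated), via alkenyl(methyl)zinc 18 (not isolated)
Conditions: BH3·SMe2, cyclohexene, toluene, 0 °C [gives (C6H11)2BH]; 16, 0 °C → rt; Zn(CH3)2, −78 °C; (2R)-(+)-3-exo-(dimethylamino)isoborneol (5 mol%); 9 (slow addition), −20 → 0 °C; aq. NH4Cl
Reagents that add atoms: none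
Why: Syn hydroboration of the terminal alkyne 16 with (C6H11)2BH puts boron on the terminal carbon and gives the (E)-alkenylborane 17, whose alkenyl group passes to zinc on treatment with Zn(CH3)2, and the alkenyl(methyl)zinc 18 then transfers only its sp2 carbon to the aldehyde carbon of 9. The closest known reaction type is the amino-alcohol-catalysed enantioselective addition of alkenylzinc reagents, generated by alkyne hydroboration and boron-to-zinc exchange, to aldehydes. The step forms the open-chain C3–C1' bond and closes no ring. The new stereocentre C3 is set by the catalyst: the zinc aminoalkoxide formed from the (2R)-(+)-amino alcohol binds the aldehyde at zinc and a second alkenylzinc at oxygen in a bicyclic transition state and should deliver the alkenyl group to the Re face of 9, which gives the (S)-allylic alcohol (R at C3 once the alkene is saturated); the (2S)-(−)-ligand is the one associated with Si-face delivery. The step needs facial selectivity at the aldehyde (secured by ligand acceleration over the uncatalysed pathway, helped by slow addition of 9 at low temperature, and independent of the remote silyloxy centre), E geometry (secured by syn hydroboration and irrelevant after step 9), and chemoselectivity for the aldehyde over the tertiary amide and over α-deprotonation (secured by the low basicity and modest reactivity of the organozinc).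

**Step 9**
Reactants: 19 N,N-diethyl-2-[(2S,3E,8S)-8-(tert-butyldimethylsilyloxy)-2-hydroxytridec-3-en-1-yl]-4,6-dimethoxybenzamide
Product: 20 N,N-diethyl-2-[(2R,8S)-8-(tert-butyldimethylsilyloxy)-2-hydroxytridecyl]-4,6-dimethoxybenzamide
Conditions: H2 (1 atm), 5% Pt/C, EtOAc, rt
Reagents that add atoms: none
Why: Heterogeneous catalytic hydrogenation should saturate the disubstituted alkene without touching arene, amide or silyl ether, platinum being chosen over palladium because it is less prone to allylic C–O hydrogenolysis and to isomerisation of the allylic alcohol, and the descriptor at the carbinol changes from S to R only through the change in substituent priority.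

**Step 10**
Reactants: 20 N,N-diethyl-2-[(2R,8S)-8-(tert-butyldimethylsilyloxy)-2-hydroxytridecyl]-4,6-dimethoxybenzamide
Product: 22 (3R)-3-[(6S)-6-hydroxyundecyl]-6,8-dimethoxy-3,4-dihydro-1H-isochromen-1-one, via diol amide 21 (not isolated)
Conditions: 3 M aq. HCl/1,4-dioxane (1:1), 80 °C
Reagents that add atoms: none
Why: Aqueous acid first hydrolyses the silyl ether, and the C3 hydroxyl then attacks the protonated ortho-amide in a 6-exo-trig N-to-O acyl transfer that expels diethylamine and gives the six-membered lactone with retention at C3, since the C3–O bond is never broken.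

**Step 11**
Reactants: 22 (3R)-3-[(6S)-6-hydroxyundecyl]-6,8-dimethoxy-3,4-dihydro-1H-isochromen-1-one
Product: 23 (3R)-8-hydroxy-3-[(6S)-6-hydroxyundecyl]-6-methoxy-3,4-dihydro-1H-isochromen-1-one
Conditions: BCl3 (3 equiv), CH2Cl2, −78 → 0 °C; H2O
Reagents that add atoms: none
Why: In this chelation-controlled Lewis-acid cleavage of an ortho-carbonyl aryl methyl ether, BCl3 bridges the lactone carbonyl and the peri C8 methoxy oxygen so that chloride should remove only that methyl group, while the C6' alcohol is held as a borate that is hydrolysed on work-up.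

**Compound list**
1 | 2,4-dimethoxybenzoic acid | COc1ccc(C(=O)O)c(OC)c1 | starting material
2 | 2,4-dimethoxybenzoyl chloride | COc1ccc(C(=O)Cl)c(OC)c1 | intermediate (not isolated)
3 | N,N-diethyl-2,4-dimethoxybenzamide | CCN(CC)C(=O)c1ccc(OC)cc1OC | intermediate
4 | allyl bromide (3-bromoprop-1-ene) | C=CCBr | starting material
5 | 6-lithio-N,N-diethyl-2,4-dimethoxybenzamide (aryllithium) | CCN(CC)C(=O)c1c([Li])cc(OC)cc1OC | intermediate (not isolated)
6 | [2-(diethylcarbamoyl)-3,5-dimethoxyphenyl]magnesium bromide | CCN(CC)C(=O)c1c([Mg]Br)cc(OC)cc1OC | intermediate (not isolated)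
7 | N,N-diethyl-2,4-dimethoxy-6-(prop-2-en-1-yl)benzamide | CCN(CC)C(=O)c1c(CC=C)cc(OC)cc1OC | intermediate
8 | N,N-diethyl-2,4-dimethoxy-6-(1,2,4-trioxolan-3-ylmethyl)benzamide (secondary ozonide) | CCN(CC)C(=O)c1c(CC2OCOO2)cc(OC)cc1OC | intermediate (not isolated)
9 | N,N-diethyl-2,4-dimethoxy-6-(2-oxoethyl)benzamide | CCN(CC)C(=O)c1c(CC=O)cc(OC)cc1OC | intermediate
10 | rac-1,2-epoxyheptane (2-pentyloxirane) | CCCCCC1CO1 | starting material
11 | (S)-1,2-epoxyheptane [(2S)-2-pentyloxirane] | CCCCC[C@H]1CO1 | intermediate
12 | 4-bromo-1-(trimethylsilyl)but-1-yne | C[Si](C)(C)C#CCCBr | starting material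
13 | [4-(trimethylsilyl)but-3-yn-1-yl]magnesium bromide | C[Si](C)(C)C#CCC[Mg]Br | intermediate (not isolated)
14 | (6S)-1-(trimethylsilyl)undec-1-yn-6-ol | CCCCC[C@H](O)CCCC#C[Si](C)(C)C | intermediate
15 | (6S)-6-(tert-butyldimethylsilyloxy)-1-(trimethylsilyl)undec-1-yne | CCCCC[C@H](O[Si](C)(C)C(C)(C)C)CCCC#C[Si](C)(C)C | intermediate
16 | (6S)-6-(tert-butyldimethylsilyloxy)undec-1-yne | CCCCC[C@H](O[Si](C)(C)C(C)(C)C)CCCC#C | intermediate
17 | [(1E,6S)-6-(tert-butyldimethylsilyloxy)undec-1-en-1-yl]dicyclohexylborane | CCCCC[C@H](O[Si](C)(C)C(C)(C)C)CCC/C=C/B(C1CCCCC1)C1CCCCC1 | intermediate (not isolated)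
18 | [(1E,6S)-6-(tert-butyldimethylsilyloxy)undec-1-en-1-yl](methyl)zinc | CCCCC[C@H](O[Si](C)(C)C(C)(C)C)CCC/C=C/[Zn]C | intermediate (not isolated)
19 | N,N-diethyl-2-[(2S,3E,8S)-8-(tert-butyldimethylsilyloxy)-2-hydroxytridec-3-en-1-yl]-4,6-dimethoxybenzamide | CCCCC[C@H](O[Si](C)(C)C(C)(C)C)CCC/C=C/[C@@H](O)Cc1cc(OC)cc(OC)c1C(=O)N(CC)CC | intermediate
20 | N,N-diethyl-2-[(2R,8S)-8-(tert-butyldimethylsilyloxy)-2-hydroxytridecyl]-4,6-dimethoxybenzamide | CCCCC[C@H](O[Si](C)(C)C(C)(C)C)CCCCC[C@@H](O)Cc1cc(OC)cc(OC)c1C(=O)N(CC)CC | intermediate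
21 | N,N-diethyl-2-[(2R,8S)-2,8-dihydroxytridecyl]-4,6-dimethoxybenzamide | CCCCC[C@H](O)CCCCC[C@@H](O)Cc1cc(OC)cc(OC)c1C(=O)N(CC)CC | intermediate (not isolated)
22 | (3R)-3-[(6S)-6-hydroxyundecyl]-6,8-dimethoxy-3,4-dihydro-1H-isochromen-1-one | CCCCC[C@H](O)CCCCC[C@@H]1Cc2cc(OC)cc(OC)c2C(=O)O1 | intermediate
23 | (3R)-8-hydroxy-3-[(6S)-6-hydroxyundecyl]-6-methoxy-3,4-dihydro-1H-isochromen-1-one | CCCCC[C@H](O)CCCCC[C@@H]1Cc2cc(OC)cc(O)c2C(=O)O1 | target

**Totals**
Total step count: 11.
Longest linear sequence: 8 steps (steps 4–11, from rac-1,2-epoxyheptane 10); the arene branch contributes steps 1–3.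

**Steps most likely to fail**

Step 8. Facial selectivity may erode because the ortho-amide carbonyl can chelate zinc and open a ligand-free addition pathway, and the enolisable arylacetaldehyde may self-condense before it is captured. The fallback sets out from alkyne 16 and aldehyde 9 and separates bond formation from stereocontrol. The same hydroboration, boron-to-zinc exchange and addition are run without amino alcohol to give the C2-epimeric mixture N,N-diethyl-2-[(2RS,3E,8S)-8-(tert-butyldimethylsilyloxy)-2-hydroxytridec-3-en-1-yl]-4,6-dimethoxybenzamide F1. Oxidation with Dess–Martin periodinane (NaHCO3, CH2Cl2, 0 °C) should give the enone N,N-diethyl-2-[(3E,8S)-8-(tert-butyldimethylsilyloxy)-2-oxotridec-3-en-1-yl]-4,6-dimethoxybenzamide F2. Corey–Bakshi–Shibata reduction with (R)-1-methyl-3,3-diphenyltetrahydro-1H,3H-pyrrolo[1,2-c][1,3,2]oxazaborole and catecholborane in toluene at −78 °C, with the alkenyl group acting as the large substituent, should give the (S)-carbinol and return to the route at 19.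

Step 3. Ozone may over-oxidise the electron-rich dimethoxyarene, and the arylacetaldehyde may be lost through enolisation, aldol condensation or air oxidation during reductive work-up. The fallback sets out from 7 and avoids ozone. Dihydroxylation with K2OsO4·2H2O (cat.) and N-methylmorpholine N-oxide in acetone/water should give the racemic diol N,N-diethyl-2-(2,3-dihydroxypropyl)-4,6-dimethoxybenzamide F3. Glycol cleavage with NaIO4 in THF/water at rt under neutral conditions then gives aldehyde 9, which is taken directly into step 8.

Step 11. The free C6' hydroxyl consumes BCl3 and may undergo substitution or elimination through its dichloroborinate, leading to incomplete or unclean ether cleavage. The fallback sets out from 22 and masks the carbinol first. Acetylation (Ac2O, pyridine, DMAP, CH2Cl2) gives (6S)-1-[(3R)-6,8-dimethoxy-1-oxo-3,4-dihydro-1H-isochromen-3-yl]undecan-6-yl acetate F4. BCl3 in CH2Cl2 at −78 → 0 °C should then give (6S)-1-[(3R)-8-hydroxy-6-methoxy-1-oxo-3,4-dihydro-1H-isochromen-3-yl]undecan-6-yl acetate F5. Methanolysis of the acetate (K2CO3, MeOH, 0 °C → rt, followed by dilute HCl to re-close any opened lactone) returns to the route at the target 23.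

**Further compounds**
F1 | step 8 | N,N-diethyl-2-[(2RS,3E,8S)-8-(tert-butyldimethylsilyloxy)-2-hydroxytridec-3-en-1-yl]-4,6-dimethoxybenzamide (C2-epimer mixture) | CCCCC[C@H](O[Si](C)(C)C(C)(C)C)CCC/C=C/C(O)Cc1cc(OC)cc(OC)c1C(=O)N(CC)CC
F2 | step 8 | N,N-diethyl-2-[(3E,8S)-8-(tert-butyldimethylsilyloxy)-2-oxotridec-3-en-1-yl]-4,6-dimethoxybenzamide | CCCCC[C@H](O[Si](C)(C)C(C)(C)C)CCC/C=C/C(=O)Cc1cc(OC)cc(OC)c1C(=O)N(CC)CC
F3 | step 3 | N,N-diethyl-2-(2,3-dihydroxypropyl)-4,6-dimethoxybenzamide (racemic) | CCN(CC)C(=O)c1c(CC(O)CO)cc(OC)cc1OC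
F4 | step 11 | (6S)-1-[(3R)-6,8-dimethoxy-1-oxo-3,4-dihydro-1H-isochromen-3-yl]undecan-6-yl acetate | CCCCC[C@H](OC(C)=O)CCCCC[C@@H]1Cc2cc(OC)cc(OC)c2C(=O)O1
F5 | step 11 | (6S)-1-[(3R)-8-hydroxy-6-methoxy-1-oxo-3,4-dihydro-1H-isochromen-3-yl]undecan-6-yl acetate | CCCCC[C@H](OC(C)=O)CCCCC[C@@H]1Cc2cc(OC)cc(O)c2C(=O)O1
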